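**Retrosynthetic overview**

1. The target is a C2-symmetric tetramer, ring A–CH2–ring B–CH2–ring C–CH2–ring D, with ring A identical to ring D (butyrylfilicinic acid) and ring B identical to ring C (butyrylphloroglucinol). Both outer aryl–CH2 bonds are cut (retro-Friedel–Crafts through a methylene trione) to give two molecules of Mannich base 8 and the bis-phloroglucinol 11.
2. Ring A/D is numbered C1 (ring C=O), C2 (butyryl carbon), C3 and C5 (enol carbons), C4 (CMe2), C6 (carbon bearing the bridge CH2). It is cut at C6–C1 and C2–C3 into an open-chain four-carbon piece C3–C6 (amino keto ester 2, which already carries the future bridge carbon) and a two-carbon piece C1–C2 carrying the butyryl group (butyrylketene 6, released in the flask from phenyl ester 5).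
3. Enabling feature: ring A is a 2-acylcyclohexane-1,3,5-trione. C1, C3 and C5 are carbonyl carbons and C2 and C6 are the nucleophilic carbons between them, so both new bonds are enolate-to-acyl bonds. The quaternary C4 leaves the precursor a single enolisable carbon (C6) and makes an aldol closure impossible.
4. Order of ring formation: rings B and C are bought as the arene of 9 and joined by formaldehyde (step 4). Ring A/D is built in step 3. Step 5 attaches two copies of it to 11 without any further ring closure.

Key step: step 3

Remark on the chemistry: the target has no stereocentre; triketone rings are drawn in the enol form of the target, and lithium enolates are treated as ionised forms of the numbered carbonyl compounds.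

**Step 1**
Reactants: 1 methyl 2,2-dimethyl-3-oxobutanoate
Product: 2 methyl 5-(dimethylamino)-2,2-dimethyl-3-oxopentanoate
Conditions: LiN(iPr)2 (1.05 equiv), THF, −78 °C; then CH2=NMe2+ I− (1.0 equiv), −78 → 0 °C; aq NaHCO3
Reagents that add atoms: N,N-dimethylmethyleneiminium iodide (Eschenmoser's salt), C=[N+](C)C.[I-]
Why: The acetyl methyl group is the only enolisable position of 1, so Mannich-type aminomethylation of its lithium enolate with the preformed iminium salt should give the β-amino ketone regiospecifically.

**Step 2**
Reactants: 3 phenyl acetate (2.1 equiv); 4 butanoyl chloride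
Product: 5 phenyl 3-oxohexanoate
Conditions: 3, LiN(iPr)2 (2.1 equiv), THF, −78 °C; then 4 (1.0 equiv), −78 °C; 1 M HCl quench at −78 °C
Reagents that add atoms: none
Why: Crossed Claisen condensation, in which the preformed lithium enolate of the phenyl ester is C-acylated by the acid chloride and the second equivalent of enolate takes up the acidic proton of the β-keto ester; the enolate and the product are kept at −78 °C until the acidic quench, where loss of phenoxide is slow.

**Step 3**
Reactants: 2 methyl 5-(dimethylamino)-2,2-dimethyl-3-oxopentanoate; 5 phenyl 3-oxohexanoate (1.2 equiv)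
Product: 8 2-butanoyl-6-[(dimethylamino)methyl]-3,5-dihydroxy-4,4-dimethylcyclohexa-2,5-dien-1-one (Mannich base of butyrylfilicinic acid), via butyrylketene 6 (not isolated), via triketo ester 7 (not isolated)
Conditions: 2, LiN(SiMe3)2 (1.05 equiv), THF, −78 °C; dropwise addition of 5 pre-treated with LiN(SiMe3)2 (1.0 equiv, THF, −78 °C); −78 → 25 °C; then LiN(SiMe3)2 (1.2 equiv), 50 °C; aq HCl to pH 6
Reagents that add atoms: none
Why: Proposed new method: LiN(SiMe3)2 converts 2 into its only possible enolate (at C4, next to the ketone) and 5 into its stabilised enolate, which on warming expels phenoxide (E1cB) to release butyrylketene 6; the enolate carbon of 2 adds to the ketene sp carbon (first C–C bond, C6–C1 of ring A) and so delivers directly the 1,3-diketone enolate of triketo ester 7, whose central carbon, after the third portion of base, attacks the neopentyl methyl ester in a 6-exo-trig Claisen (Dieckmann-type) closure with loss of methoxide (second C–C bond, C2–C3), the six-membered carbocycle being the only ring that closes. The closest known reaction types are the E1cB acyl transfer of aryl acetoacetates through acetylketene, the C-acetoacetylation of enolates by diketene, and the biomimetic Claisen cyclisation of 3,5,7-triketo esters to acylphloroglucinols. No stereocentre is formed. The step needs C- over O-acylation, Claisen over aldol closure and carbocycle over pyranone formation: an O-acylated enol ester would itself be an E1cB-active ester and should revert to ketene and enolate until the irreversible C–C bond is made, the only aldol alternative would need the quaternary CMe2 carbon as nucleophile and is impossible, the gem-dimethyl group favours closure (Thorpe–Ingold effect), and the product leaves the equilibrium as its doubly deprotonated vinylogous acid. Slow addition of the enolate of 5 to the enolate of 2 should keep the ketene concentration low and suppress its dimerisation to a pyranone.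

**Step 4**
Reactants: 9 1-(2,4,6-trihydroxyphenyl)butan-1-one (phlorobutyrophenone, 2.2 equiv per formaldehyde)
Product: 11 1,1'-[methylenebis(2,4,6-trihydroxy-3,1-phenylene)]di(butan-1-one), via hydroxymethyl adduct 10 (not isolated)
Conditions: 37% aq CH2O (0.45 equiv), cat. HCl, MeOH–H2O, 25 °C
Reagents that add atoms: formaldehyde, C=O
Why: Phenol–formaldehyde condensation (Lederer–Manasse hydroxymethylation followed by Friedel–Crafts alkylation of a second arene) is the classical way to methylene-bis-acylphloroglucinols; the two free ring carbons of 9 are equivalent and the deficit of formaldehyde should limit chain growth.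

**Step 5**
Reactants: 8 Mannich base of butyrylfilicinic acid (2.2 equiv); 11 methylenebis(phlorobutyrophenone)
Product: 14 CNP0110234.0 (target), via methylene trione 12 (not isolated), via mono-adduct 13 (not isolated)
Conditions: 1,4-dioxane, 85 °C, argon sweep
Reagents that add atoms: none
Why: Thermal loss of dimethylamine from the zwitterionic Mannich base gives the quinone-methide-like 2-methylene trione, which undergoes Friedel–Crafts-type conjugate addition by the single unsubstituted carbon of each phloroglucinol ring of 11 (the Mannich-base route used for alkylidene-bridged acylphloroglucinols); 8 has no free ring carbon and so cannot condense with itself.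

**Compound list**

1 | methyl 2,2-dimethyl-3-oxobutanoate | COC(=O)C(C)(C)C(C)=O | starting material
2 | methyl 5-(dimethylamino)-2,2-dimethyl-3-oxopentanoate | COC(=O)C(C)(C)C(=O)CCN(C)C | intermediate
3 | phenyl acetate | CC(=O)Oc1ccccc1 | starting material
4 | butanoyl chloride | CCCC(=O)Cl | starting material
5 | phenyl 3-oxohexanoate | CCCC(=O)CC(=O)Oc1ccccc1 | intermediate
6 | butyrylketene (hex-1-ene-1,3-dione) | CCCC(=O)C=C=O | intermediate (not isolated)
7 | methyl 4-[(dimethylamino)methyl]-2,2-dimethyl-3,5,7-trioxodecanoate (racemic, configurationally labile, enolised) | COC(=O)C(C)(C)C(=O)C(CN(C)C)C(=O)CC(=O)CCC | intermediate (not isolated)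
8 | 2-butanoyl-6-[(dimethylamino)methyl]-3,5-dihydroxy-4,4-dimethylcyclohexa-2,5-dien-1-one | CCCC(=O)C1=C(O)C(C)(C)C(O)=C(CN(C)C)C1=O | intermediate
9 | 1-(2,4,6-trihydroxyphenyl)butan-1-one | CCCC(=O)c1c(O)cc(O)cc1O | starting material
10 | 1-[2,4,6-trihydroxy-3-(hydroxymethyl)phenyl]butan-1-one | CCCC(=O)c1c(O)cc(O)c(CO)c1O | intermediate (not isolated)
11 | 1,1'-[methylenebis(2,4,6-trihydroxy-3,1-phenylene)]di(butan-1-one) | CCCC(=O)c1c(O)cc(O)c(Cc2c(O)cc(O)c(C(=O)CCC)c2O)c1O | intermediate
12 | 2-butanoyl-3-hydroxy-4,4-dimethyl-6-methylidenecyclohex-2-ene-1,5-dione | CCCC(=O)C1=C(O)C(C)(C)C(=O)C(=C)C1=O | intermediate (not isolated)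
13 | 2-butanoyl-6-[[3-butanoyl-5-[(3-butanoyl-2,4,6-trihydroxyphenyl)methyl]-2,4,6-trihydroxyphenyl]methyl]-3,5-dihydroxy-4,4-dimethylcyclohexa-2,5-dien-1-one | CCCC(=O)C1=C(O)C(C)(C)C(O)=C(Cc2c(O)c(Cc3c(O)cc(O)c(C(=O)CCC)c3O)c(O)c(C(=O)CCC)c2O)C1=O | intermediate (not isolated)
14 | CNP0110234.0: 6,6'-[methylenebis[(5-butanoyl-2,4,6-trihydroxy-3,1-phenylene)methylene]]bis(2-butanoyl-3,5-dihydroxy-4,4-dimethylcyclohexa-2,5-dien-1-one) | CCCC(=O)C1=C(O)C(C)(C)C(O)=C(Cc2c(O)c(Cc3c(O)c(CC4=C(O)C(C)(C)C(O)=C(C(=O)CCC)C4=O)c(O)c(C(=O)CCC)c3O)c(O)c(C(=O)CCC)c2O)C1=O | target

**Step count**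

Total steps: 5. Longest linear sequence: 3 steps (1 → 3 → 5, or equally 2 → 3 → 5).

**Steps most likely to fail**

1. Step 3 (bears the label "Proposed new method:"). The release of the ketene from the enolate of 5 may be too slow, or the ketene may be consumed by O-acylation or by dimerisation to a pyranone before the C-acylation and ring closure take place. The fallback uses known chemistry, sets out from 9 and returns at 8. Dearomatising C,C-dimethylation of 9 with MeI (2.2 equiv) and NaOMe in MeOH at 0–25 °C should give, after separation from mono- and trimethylated material, 2-butanoyl-3,5-dihydroxy-4,4-dimethylcyclohexa-2,5-dien-1-one (butyrylfilicinic acid) F1. Mannich aminomethylation of F1 at its only free ring carbon with Eschenmoser's salt in MeCN at 25 °C should then give 8.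

2. Step 5. The double alkylation may stop after one arm, and the liberated amine may trigger retro-Mannich cleavage and methylene-bridge scrambling between the rings. The fallback sets out from 8 and 9, bypasses 11 and returns at 14. Heating 8 with an excess of 9 (3 equiv) in 1,4-dioxane at 85 °C should give 2-butanoyl-6-[(3-butanoyl-2,4,6-trihydroxyphenyl)methyl]-3,5-dihydroxy-4,4-dimethylcyclohexa-2,5-dien-1-one (norflavaspidic acid BB) F2, the excess of 9 suppressing double alkylation. Condensation of F2 with 37% aq CH2O (0.5 equiv) and cat. HCl in MeOH–H2O at 25 °C should then join two molecules at their single free aromatic carbon to give 14.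

3. Step 4. Condensation may run on past the dimer to higher methylene-bridged oligomers, because 11 keeps one reactive carbon on each ring. The fallback sets out from 9 and returns at 11. Aminomethylation of 9 with Eschenmoser's salt (1.0 equiv) in MeCN at 0–25 °C should give 1-[3-[(dimethylamino)methyl]-2,4,6-trihydroxyphenyl]butan-1-one F3. Heating F3 with an excess of 9 (3 equiv) in 1,4-dioxane at 85 °C should then give 11 by amine loss and Friedel–Crafts-type addition, so that exactly one methylene bridge is made.

**Further compounds**

F1 | step 3 | 2-butanoyl-3,5-dihydroxy-4,4-dimethylcyclohexa-2,5-dien-1-one (butyrylfilicinic acid) | CCCC(=O)C1=C(O)C(C)(C)C(O)=CC1=O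
F2 | step 5 | 2-butanoyl-6-[(3-butanoyl-2,4,6-trihydroxyphenyl)methyl]-3,5-dihydroxy-4,4-dimethylcyclohexa-2,5-dien-1-one (norflavaspidic acid BB) | CCCC(=O)C1=C(O)C(C)(C)C(O)=C(Cc2c(O)cc(O)c(C(=O)CCC)c2O)C1=O
F3 | step 4 | 1-[3-[(dimethylamino)methyl]-2,4,6-trihydroxyphenyl]butan-1-one | CCCC(=O)c1c(O)cc(O)c(CN(C)C)c1O
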